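**Plan**

- Retrosynthetic cuts: the five silyl ethers come off last. Ring A is a C-acylphloroglucinol (oxygen on C5 and C7, the side chain on C8, the C4 carbonyl on C4a), so it is cut at C4a–C5. This leads back to an acylketene, masked as a dioxinone, on an arm at C8a of a (2S)-2-aryl-2,3-dihydropyran-4-one.
- The pyranone is cut at C8–C8a (dioxinone γ-carbanion plus a 6-aryl-4-methoxy-5,6-dihydropyran-2-one), and that lactone at C2–C3 and O1–C8a (aryl aldehyde plus Brassard's diene).
- The dihydrobenzofuran aldehyde is cut at C2–C3 (carbene C–H insertion), at C3–C3a (aryllithium plus nitrile) and at the O–CH2 bond (Mitsunobu).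
- Forward order of rings: dihydrobenzofuran (step 7), ring C as the lactone (step 11) and then as the pyranone carrying the arm (step 15), ring A (step 16), then desilylation.
- Stereochemistry: dihydrobenzofuran C3 from the Rh2(R-PTAD)4-catalysed C–H insertion and C2 from acid equilibration to trans; flavanone C2 from the (S)-BINOL/Ti(OiPr)4-catalysed hetero-Diels–Alder reaction; the E-alkene from SeO2 oxidation of a prenyl group.

Key step: step 16

Abbreviations: Ar* = (2R,3R)-3-[3,5-bis(tert-butyldimethylsilyloxy)phenyl]-6-(tert-butyldimethylsilyloxy)-2-[4-(tert-butyldimethylsilyloxy)phenyl]-2,3-dihydrobenzofuran-5-yl; MOM = methoxymethyl; TBS = tert-butyldimethylsilyl. Flavanone numbering (C2, C3, C4, C4a, C5–C8, C8a) is used for the pyranone and its arm.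

Assumption: the sense of induction of Rh2(R-PTAD)4 (step 7) and of (S)-BINOL/Ti(OiPr)4 (step 11) is assigned by analogy with simpler substrates; should either prove opposite, the mirror-image catalyst is used and nothing else changes.

**Route**

Step 1
Reactants: 1 4-hydroxybenzyl alcohol
Product: 2 4-(methoxymethoxy)benzyl alcohol
Conditions: MOMCl, K2CO3, acetone, 0 °C → rt
Reagents that add atoms: chloromethyl methyl ether, COCCl
Why: Williamson etherification of the phenoxide, the only oxygen that K2CO3 deprotonates, so the benzylic alcohol stays free.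

Step 2
Reactants: 3 5-bromo-2,4-dihydroxybenzaldehyde; 2 4-(methoxymethoxy)benzyl alcohol
Product: 4 5-bromo-2-hydroxy-4-{[4-(methoxymethoxy)benzyl]oxy}benzaldehyde
Conditions: PPh3, DIAD, THF, 0 °C → rt
Reagents that add atoms: none
Why: Mitsunobu etherification goes to the 4-hydroxyl, which is the more acidic phenol and is not held in the hydrogen bond to the formyl group, a selectivity established for 2,4-dihydroxybenzaldehydes.

Step 3
Reactants: 4 5-bromo-2-hydroxy-4-{[4-(methoxymethoxy)benzyl]oxy}benzaldehyde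
Product: 5 5-bromo-2-(methoxymethoxy)-4-{[4-(methoxymethoxy)benzyl]oxy}benzaldehyde
Conditions: MOMCl, iPr2NEt, CH2Cl2, 0 °C → rt
Reagents that add atoms: chloromethyl methyl ether, COCCl
Why: O-alkylation of the remaining phenol with the reactive α-chloro ether gives a MOM ether that survives the organolithium and hydrazine steps.

Step 4
Reactants: 5 5-bromo-2-(methoxymethoxy)-4-{[4-(methoxymethoxy)benzyl]oxy}benzaldehyde
Product: 6 2-[5-bromo-2-(methoxymethoxy)-4-{[4-(methoxymethoxy)benzyl]oxy}phenyl]-1,3-dioxolane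
Conditions: Me3SiOCH2CH2OSiMe3, TMSOTf (2 mol %), CH2Cl2, −78 °C; pyridine quench
Reagents that add atoms: 1,2-bis(trimethylsilyloxy)ethane, C[Si](C)(C)OCCO[Si](C)(C)C
Why: Noyori acetalisation under aprotic conditions at low temperature masks the aldehyde without touching the MOM ethers or the acid-labile alkoxybenzyl ether.

Step 5
Reactants: 7 3,5-dihydroxybenzonitrile
Product: 8 3,5-bis(methoxymethoxy)benzonitrile
Conditions: MOMCl, iPr2NEt, CH2Cl2, 0 °C → rt
Reagents that add atoms: chloromethyl methyl ether, COCCl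
Why: Double O-alkylation of the phenols, which gives the electrophile for the diaryl carbon in one step.

Step 6
Reactants: 6 2-[5-bromo-2-(methoxymethoxy)-4-{[4-(methoxymethoxy)benzyl]oxy}phenyl]-1,3-dioxolane; 8 3,5-bis(methoxymethoxy)benzonitrile
Product: 10 [3,5-bis(methoxymethoxy)phenyl][5-(1,3-dioxolan-2-yl)-4-(methoxymethoxy)-2-{[4-(methoxymethoxy)benzyl]oxy}phenyl]methanone hydrazone (E/Z mixture), via N-H ketimine 9 (not isolated)
Conditions: n-BuLi, THF, −78 °C; 8, −78 → 0 °C; AcOH, then N2H4·H2O, EtOH, 60 °C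
Reagents that add atoms: hydrazine, NN
Why: Bromine–lithium exchange and addition of the aryllithium to the nitrile give the N-H ketimine, which undergoes transimination with hydrazine (loss of ammonia) much more readily than the hindered ketone would condense, so no oxidation-level change is needed.

Step 7
Reactants: 10 the hydrazone
Product: 12 (2S,3R)-3-[3,5-bis(methoxymethoxy)phenyl]-5-(1,3-dioxolan-2-yl)-6-(methoxymethoxy)-2-[4-(methoxymethoxy)phenyl]-2,3-dihydrobenzofuran (cis), via diazo compound 11 (not isolated)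
Conditions: MnO2, MeCN, 0 °C, filtration through Celite; Rh2(R-PTAD)4 (1 mol %), MeCN, 0 °C → rt
Reagents that add atoms: none
Why: Oxidation gives the donor/donor diazo compound, whose rhodium carbene undergoes intramolecular 1,5 C–H insertion into the benzylic C–H of the neighbouring aryloxymethyl group; the chiral carboxylate catalyst sets C3 as R, and the concerted insertion gives the cis-2,3-diaryl ring (C2 S) that is general for this reaction class.

Step 8
Reactants: 12 the cis-dihydrobenzofuran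
Product: 13 (2R,3R)-3-(3,5-dihydroxyphenyl)-6-hydroxy-2-(4-hydroxyphenyl)-2,3-dihydrobenzofuran-5-carbaldehyde (trans)
Conditions: HCl (3 M aq.), MeOH/THF, 50 °C
Reagents that add atoms: water, O
Why: Acid-catalysed acetal cleavage removes the four MOM ethers and the dioxolane, and the same acid reversibly ionises the C2–O1 bond to the para-hydroxybenzyl cation, which recloses to the thermodynamically preferred trans-2,3-diaryl isomer (acid-mediated C2 epimerisation known for 2-(4-hydroxyphenyl)dihydrobenzofurans), so C2 becomes R while C3 is not touched.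

Step 9
Reactants: 13 the tetraphenol aldehyde
Product: 14 Ar*–CHO, the tetrakis(tert-butyldimethylsilyl) ether of 13
Conditions: TBSCl, imidazole, DMAP (cat.), DMF, rt
Reagents that add atoms: tert-butyldimethylsilyl chloride, CC(C)(C)[Si](C)(C)Cl
Why: Silylation of all four phenols gives ethers that tolerate Lewis acid, lithium enolate and heat, and that fluoride removes at the end without acid or base.

Step 10
Reactants: 15 methyl (E)-3-methoxybut-2-enoate
Product: 16 1,3-dimethoxy-1-(trimethylsilyloxy)buta-1,3-diene (Brassard's diene; ketene acetal geometry not defined)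
Conditions: LiN(iPr)2, THF, −78 °C; TMSCl
Reagents that add atoms: chlorotrimethylsilane, C[Si](C)(C)Cl
Why: Kinetic γ-deprotonation of the vinylogous ester and O-silylation of the dienolate give the silyl ketene acetal diene.

Step 11
Reactants: 14 Ar*–CHO; 16 Brassard's diene
Product: 18 (6S)-6-Ar*-4-methoxy-5,6-dihydro-2H-pyran-2-one, via aldol adduct 17 (not isolated)
Conditions: (S)-BINOL, Ti(OiPr)4 (20 mol % each), 4 Å molecular sieves, THF, 0 °C → rt; then TFA, CH2Cl2, 0 °C
Reagents that add atoms: none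
Why: Catalytic asymmetric hetero-Diels–Alder reaction of Brassard's diene, which with BINOL/Ti(OiPr)4 runs through a vinylogous Mukaiyama aldol adduct that lactonises with TFA; the chiral titanium complex shields one face of the aldehyde and sets C6 of the lactone (the later flavanone C2) as S, the remote stereocentres of the aldehyde having little influence.

Step 12
Reactants: 19 2,2,6-trimethyl-4H-1,3-dioxin-4-one; 20 prenyl bromide
Product: 21 2,2-dimethyl-6-(4-methylpent-3-en-1-yl)-4H-1,3-dioxin-4-one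
Conditions: LiN(iPr)2, THF, −78 °C; 20, DMPU, −78 → −20 °C
Reagents that add atoms: none
Why: The lithium dienolate of the dioxinone is alkylated by the allylic bromide at the γ-carbon (the 6-methyl group) in the presence of a polar additive, a known way to 6-alkenyl dioxinones.

Step 13
Reactants: 21 the prenylated dioxinone
Product: 22 6-[(3E)-5-hydroxy-4-methylpent-3-en-1-yl]-2,2-dimethyl-4H-1,3-dioxin-4-one
Conditions: SeO2 (0.2 equiv), t-BuOOH, salicylic acid (cat.), CH2Cl2, rt
Reagents that add atoms: tert-butyl hydroperoxide, CC(C)(C)OO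
Why: Allylic oxidation by SeO2 (ene reaction, then 2,3-sigmatropic shift) attacks the E-methyl group of the electron-rich trisubstituted alkene and gives the (E)-allylic alcohol, while the electron-poor dioxinone alkene is left alone.

Step 14
Reactants: 22 the allylic alcohol
Product: 23 6-[(3E)-5-(tert-butyldimethylsilyloxy)-4-methylpent-3-en-1-yl]-2,2-dimethyl-4H-1,3-dioxin-4-one
Conditions: TBSCl, imidazole, CH2Cl2, rt
Reagents that add atoms: tert-butyldimethylsilyl chloride, CC(C)(C)[Si](C)(C)Cl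
Why: Silylation of the primary alcohol keeps it from trapping the acylketene later and puts it in the same protecting-group class as the phenols.

Step 15
Reactants: 18 the (6S)-methoxy lactone; 23 the silylated dioxinone arm
Product: 25 (2S)-2-Ar*-6-[(3E)-5-(tert-butyldimethylsilyloxy)-1-(2,2-dimethyl-4-oxo-4H-1,3-dioxin-6-yl)-4-methylpent-3-en-1-yl]-2,3-dihydro-4H-pyran-4-one (both epimers at the side-chain CH), via lactol 24 (not isolated)
Conditions: 23 (2 equiv), LiN(iPr)2, THF, −78 °C; 18, −78 → −40 °C; AcOH; then PPTS (cat.), water-saturated CH2Cl2, rt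
Reagents that add atoms: water, O
Why: Claisen-type addition of the γ-carbon of the lithium dienolate to the lactone carbonyl gives a lactol, which with mild acid loses water to a 4-methoxypyranylium-type cation that is hydrolysed to the transposed enone (Stork–Danheiser-type transposition of a vinylogous ester); this forms the C8–C8a bond, C2 is not touched, and the new CH centre forms as a mixture that is lost in the next step.

Step 16
Reactants: 25 the dioxinone-bearing dihydropyranone
Product: 27 (2S)-2-Ar*-8-[(2E)-4-(tert-butyldimethylsilyloxy)-3-methylbut-2-en-1-yl]-5,7-dihydroxy-2,3-dihydro-4H-chromen-4-one, via acylketene 26 (not isolated)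
Conditions: toluene (0.005 M), 4 Å molecular sieves, 110 °C
Reagents that add atoms: none
Why: Proposed new method: heating expels acetone from the dioxinone by retro-hetero-Diels–Alder reaction to give acylketene 26; enolisation of the C7 ketone toward C8, whose proton is flanked by that ketone and by the vinylogous ester of the pyranone, gives a (Z)-dienylketene C4a=C8a–C8=C7–C6=C5=O that closes the C4a–C5 bond, and two proton shifts aromatise ring A. The closest known reactions are the thermolysis of keto-dioxinones to acylketenes followed by polyketide-type aromatisation, and the 6π electrocyclisation of dienylketenes to phenols in the Danheiser and Dötz benzannulations; neither has been run on a 2,3-dihydropyran-4-one. The six-membered carbocycle closes by thermal disrotatory 6π electrocyclisation, which in polar terms is a 6-exo-dig C-acylation of the nucleophilic α-carbon of the β-alkoxy enone by the ketene. No stereocentre is created, both C8 epimers converge on the same arene, and the neutral medium leaves the base-labile C2 centre and the dihydrobenzofuran untouched. The step needs C-acylation at C4a to win over ketene dimerisation, capture by outside nucleophiles and the aldol (orsellinate) mode of folding: high dilution, molecular sieves and full silylation of the hydroxyls serve the first two, the ring oxygen is an ether and cannot give a pyrone, and the pyranone ring holds the C4 carbonyl trans to the arm across C4a=C8a so that only C4a can reach the ketene.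

Step 17
Reactants: 27 the pentasilylated flavanone
Product: 28 (2S)-2-[(2R,3R)-3-(3,5-dihydroxyphenyl)-6-hydroxy-2-(4-hydroxyphenyl)-2,3-dihydrobenzofuran-5-yl]-5,7-dihydroxy-8-[(2E)-4-hydroxy-3-methylbut-2-en-1-yl]-2,3-dihydro-4H-chromen-4-one (CNP0235407.2)
Conditions: HF·pyridine, pyridine, THF, 0 °C → rt
Reagents that add atoms: none
Why: Fluoride-mediated desilylation of the four aryl ethers and the primary ether; the buffered reagent is not basic enough to open the flavanone to the chalcone and not acidic enough to ionise the allylic alcohol or the dihydrobenzofuran C2–O bond.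

**Compound list**

1 | 4-hydroxybenzyl alcohol | OCc1ccc(O)cc1 | starting material
2 | 4-(methoxymethoxy)benzyl alcohol | COCOc1ccc(CO)cc1 | intermediate
3 | 5-bromo-2,4-dihydroxybenzaldehyde | O=Cc1cc(Br)c(O)cc1O | starting material
4 | 5-bromo-2-hydroxy-4-{[4-(methoxymethoxy)benzyl]oxy}benzaldehyde | O=Cc1cc(Br)c(OCc2ccc(OCOC)cc2)cc1O | intermediate
5 | 5-bromo-2-(methoxymethoxy)-4-{[4-(methoxymethoxy)benzyl]oxy}benzaldehyde | O=Cc1cc(Br)c(OCc2ccc(OCOC)cc2)cc1OCOC | intermediate
6 | 2-[5-bromo-2-(methoxymethoxy)-4-{[4-(methoxymethoxy)benzyl]oxy}phenyl]-1,3-dioxolane | Brc1cc(C2OCCO2)c(OCOC)cc1OCc1ccc(OCOC)cc1 | intermediate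
7 | 3,5-dihydroxybenzonitrile | N#Cc1cc(O)cc(O)c1 | starting material
8 | 3,5-bis(methoxymethoxy)benzonitrile | N#Cc1cc(OCOC)cc(OCOC)c1 | intermediate
9 | N-H ketimine from the aryllithium of 6 and 8 | N=C(c1cc(OCOC)cc(OCOC)c1)c1cc(C2OCCO2)c(OCOC)cc1OCc1ccc(OCOC)cc1 | intermediate (not isolated)
10 | hydrazone of the diaryl ketone (E/Z mixture) | NN=C(c1cc(OCOC)cc(OCOC)c1)c1cc(C2OCCO2)c(OCOC)cc1OCc1ccc(OCOC)cc1 | intermediate
11 | diaryldiazomethane from 10 | [N-]=[N+]=C(c1cc(OCOC)cc(OCOC)c1)c1cc(C2OCCO2)c(OCOC)cc1OCc1ccc(OCOC)cc1 | intermediate (not isolated)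
12 | (2S,3R)-3-[3,5-bis(methoxymethoxy)phenyl]-5-(1,3-dioxolan-2-yl)-6-(methoxymethoxy)-2-[4-(methoxymethoxy)phenyl]-2,3-dihydrobenzofuran (cis) | O1CCOC1c1cc3c(cc1OCOC)O[C@H](c1ccc(OCOC)cc1)[C@@H]3c1cc(OCOC)cc(OCOC)c1 | intermediate
13 | (2R,3R)-3-(3,5-dihydroxyphenyl)-6-hydroxy-2-(4-hydroxyphenyl)-2,3-dihydrobenzofuran-5-carbaldehyde (trans) | O=Cc1cc3c(cc1O)O[C@@H](c1ccc(O)cc1)[C@@H]3c1cc(O)cc(O)c1 | intermediate
14 | Ar*–CHO, tetrakis-TBS ether of 13 | O=Cc1cc3c(cc1O[Si](C)(C)C(C)(C)C)O[C@@H](c1ccc(O[Si](C)(C)C(C)(C)C)cc1)[C@@H]3c1cc(O[Si](C)(C)C(C)(C)C)cc(O[Si](C)(C)C(C)(C)C)c1 | intermediate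
15 | methyl (E)-3-methoxybut-2-enoate | CO/C(C)=C/C(=O)OC | starting material
16 | 1,3-dimethoxy-1-(trimethylsilyloxy)buta-1,3-diene (Brassard's diene) | C=C(OC)C=C(OC)O[Si](C)(C)C | intermediate
17 | methyl (2E,5S)-5-Ar*-3-methoxy-5-(trimethylsilyloxy)pent-2-enoate | COC(=O)/C=C(/OC)C[C@@H](c1cc3c(cc1O[Si](C)(C)C(C)(C)C)O[C@@H](c1ccc(O[Si](C)(C)C(C)(C)C)cc1)[C@@H]3c1cc(O[Si](C)(C)C(C)(C)C)cc(O[Si](C)(C)C(C)(C)C)c1)O[Si](C)(C)C | intermediate (not isolated)
18 | (6S)-6-Ar*-4-methoxy-5,6-dihydro-2H-pyran-2-one | COC1=CC(=O)O[C@H](c2cc3c(cc2O[Si](C)(C)C(C)(C)C)O[C@@H](c2ccc(O[Si](C)(C)C(C)(C)C)cc2)[C@@H]3c2cc(O[Si](C)(C)C(C)(C)C)cc(O[Si](C)(C)C(C)(C)C)c2)C1 | intermediate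
19 | 2,2,6-trimethyl-4H-1,3-dioxin-4-one | CC1=CC(=O)OC(C)(C)O1 | starting material
20 | prenyl bromide (1-bromo-3-methylbut-2-ene) | CC(C)=CCBr | starting material
21 | 2,2-dimethyl-6-(4-methylpent-3-en-1-yl)-4H-1,3-dioxin-4-one | CC(C)=CCCC1=CC(=O)OC(C)(C)O1 | intermediate
22 | 6-[(3E)-5-hydroxy-4-methylpent-3-en-1-yl]-2,2-dimethyl-4H-1,3-dioxin-4-one | C/C(=C\CCC1=CC(=O)OC(C)(C)O1)CO | intermediate
23 | 6-[(3E)-5-(tert-butyldimethylsilyloxy)-4-methylpent-3-en-1-yl]-2,2-dimethyl-4H-1,3-dioxin-4-one | C/C(=C\CCC1=CC(=O)OC(C)(C)O1)CO[Si](C)(C)C(C)(C)C | intermediate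
24 | (6S)-6-Ar*-2-[(3E)-5-(tert-butyldimethylsilyloxy)-1-(2,2-dimethyl-4-oxo-4H-1,3-dioxin-6-yl)-4-methylpent-3-en-1-yl]-4-methoxy-5,6-dihydro-2H-pyran-2-ol (mixture at C2 and at the side-chain CH) | C/C(=C\CC(C1=CC(=O)OC(C)(C)O1)C1(O)C=C(OC)C[C@@H](c2cc3c(cc2O[Si](C)(C)C(C)(C)C)O[C@@H](c2ccc(O[Si](C)(C)C(C)(C)C)cc2)[C@@H]3c2cc(O[Si](C)(C)C(C)(C)C)cc(O[Si](C)(C)C(C)(C)C)c2)O1)CO[Si](C)(C)C(C)(C)C | intermediate (not isolated)
25 | (2S)-2-Ar*-6-[(3E)-5-(tert-butyldimethylsilyloxy)-1-(2,2-dimethyl-4-oxo-4H-1,3-dioxin-6-yl)-4-methylpent-3-en-1-yl]-2,3-dihydro-4H-pyran-4-one (both epimers at the side-chain CH) | C/C(=C\CC(C1=CC(=O)OC(C)(C)O1)C1=CC(=O)C[C@@H](c2cc3c(cc2O[Si](C)(C)C(C)(C)C)O[C@@H](c2ccc(O[Si](C)(C)C(C)(C)C)cc2)[C@@H]3c2cc(O[Si](C)(C)C(C)(C)C)cc(O[Si](C)(C)C(C)(C)C)c2)O1)CO[Si](C)(C)C(C)(C)C | intermediate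
26 | acylketene from 25 after loss of acetone (arm = CH bearing the O=C=CH–C(=O)– group and the silyloxy-methylbutenyl chain) | C/C(=C\CC(C(=O)C=C=O)C1=CC(=O)C[C@@H](c2cc3c(cc2O[Si](C)(C)C(C)(C)C)O[C@@H](c2ccc(O[Si](C)(C)C(C)(C)C)cc2)[C@@H]3c2cc(O[Si](C)(C)C(C)(C)C)cc(O[Si](C)(C)C(C)(C)C)c2)O1)CO[Si](C)(C)C(C)(C)C | intermediate (not isolated)
27 | (2S)-2-Ar*-8-[(2E)-4-(tert-butyldimethylsilyloxy)-3-methylbut-2-en-1-yl]-5,7-dihydroxy-2,3-dihydro-4H-chromen-4-one | C/C(=C\Cc1c(O)cc(O)c2c1O[C@H](c1cc3c(cc1O[Si](C)(C)C(C)(C)C)O[C@@H](c1ccc(O[Si](C)(C)C(C)(C)C)cc1)[C@@H]3c1cc(O[Si](C)(C)C(C)(C)C)cc(O[Si](C)(C)C(C)(C)C)c1)CC2=O)CO[Si](C)(C)C(C)(C)C | intermediate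
28 | (2S)-2-[(2R,3R)-3-(3,5-dihydroxyphenyl)-6-hydroxy-2-(4-hydroxyphenyl)-2,3-dihydrobenzofuran-5-yl]-5,7-dihydroxy-8-[(2E)-4-hydroxy-3-methylbut-2-en-1-yl]-2,3-dihydro-4H-chromen-4-one | C/C(=C\Cc1c(O)cc(O)c2c1O[C@H](c1cc3c(cc1O)O[C@@H](c1ccc(O)cc1)[C@@H]3c1cc(O)cc(O)c1)CC2=O)CO | target

**Step count and risks**

Total step count: 17. Longest linear sequence: 12 steps (steps 1, 2, 3, 4, 6, 7, 8, 9, 11, 15, 16, 17).

Steps most likely to fail:

1. Step 16 (key step). What may go wrong: the acylketene may be consumed by dimerisation, or by hydration and decarboxylation with traces of water, faster than its enol form closes onto C4a. Fallback, from 25 back to 27, using known chemistry in an ionic rather than a pericyclic closure: heating 25 in toluene with methanol at 110 °C should trap the acylketene as the methyl β-keto ester F1. Treatment of F1 with NaH in THF (0 °C → rt) should deprotonate C6 and C8; the extended enolate then attacks the ester through C4a in a Dieckmann-type Claisen condensation, and loss of methoxide with enolisation gives 27.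

2. Step 15. What may go wrong: the hindered secondary γ-carbon of the dienolate may add too slowly to the deactivated lactone carbonyl, so that proton abstraction at C5 of the lactone with β-elimination of the carboxylate (loss of the C6 stereocentre) or attack through the α-carbon of the dienolate takes over. Fallback, from 18 and 19 back to 25, with the order of bond formation reversed: the unhindered lithium dienolate of the parent dioxinone 19 (LiN(iPr)2, THF, −78 °C) is added to 18 and the lactol is dehydrated with PPTS as in step 15, giving (2S)-2-Ar*-6-[(2,2-dimethyl-4-oxo-4H-1,3-dioxin-6-yl)methyl]-2,3-dihydro-4H-pyran-4-one F2. C-alkylation of its doubly vinylogous active methylene (C8) with prenyl bromide 20 (K2CO3, acetone) should give the C8-prenyl compound F3. SeO2/t-BuOOH oxidation as in step 13 should give the (E)-allylic alcohol F4, and TBSCl/imidazole returns to 25.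

3. Step 11. What may go wrong: low conversion and poor facial selectivity, because the aldehyde is electron-rich and carries a bulky ortho-silyloxy group. Fallback, from 14 (with 19) back to 18, through a catalytic asymmetric vinylogous Mukaiyama aldol addition instead of the cycloaddition: 19 is converted (LiN(iPr)2, TMSCl) into the silyl dienol ether 2,2-dimethyl-6-methylidene-4-(trimethylsilyloxy)-6H-1,3-dioxine F5. F5 is added to 14 with Cu(OTf)2, the appropriate antipode of Tol-BINAP and Bu4N[Ph3SiF2] as catalyst, and acidic work-up gives the (S)-6-(2-Ar*-2-hydroxyethyl)-2,2-dimethyl-4H-1,3-dioxin-4-one F6. Heating F6 in toluene at 110 °C releases acetone, and the δ-hydroxyl traps the acylketene to give (6S)-6-Ar*-dihydro-2H-pyran-2,4(3H)-dione F7. O-methylation of its enol (Me2SO4, K2CO3, acetone) returns to 18.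

**Further compounds**

F1 | step 16 | methyl β-keto ester from methanol capture of acylketene 26 (arm = CH bearing the –C(=O)CH2CO2Me group) | C/C(=C\CC(C(=O)CC(=O)OC)C1=CC(=O)C[C@@H](c2cc3c(cc2O[Si](C)(C)C(C)(C)C)O[C@@H](c2ccc(O[Si](C)(C)C(C)(C)C)cc2)[C@@H]3c2cc(O[Si](C)(C)C(C)(C)C)cc(O[Si](C)(C)C(C)(C)C)c2)O1)CO[Si](C)(C)C(C)(C)C
F2 | step 15 | (2S)-2-Ar*-6-[(2,2-dimethyl-4-oxo-4H-1,3-dioxin-6-yl)methyl]-2,3-dihydro-4H-pyran-4-one | O=C1C=C(CC2=CC(=O)OC(C)(C)O2)O[C@H](c2cc3c(cc2O[Si](C)(C)C(C)(C)C)O[C@@H](c2ccc(O[Si](C)(C)C(C)(C)C)cc2)[C@@H]3c2cc(O[Si](C)(C)C(C)(C)C)cc(O[Si](C)(C)C(C)(C)C)c2)C1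
F3 | step 15 | (2S)-2-Ar*-6-[1-(2,2-dimethyl-4-oxo-4H-1,3-dioxin-6-yl)-4-methylpent-3-en-1-yl]-2,3-dihydro-4H-pyran-4-one | O=C1C=C(C(CC=C(C)C)C2=CC(=O)OC(C)(C)O2)O[C@H](c2cc3c(cc2O[Si](C)(C)C(C)(C)C)O[C@@H](c2ccc(O[Si](C)(C)C(C)(C)C)cc2)[C@@H]3c2cc(O[Si](C)(C)C(C)(C)C)cc(O[Si](C)(C)C(C)(C)C)c2)C1
F4 | step 15 | (2S)-2-Ar*-6-[(3E)-1-(2,2-dimethyl-4-oxo-4H-1,3-dioxin-6-yl)-5-hydroxy-4-methylpent-3-en-1-yl]-2,3-dihydro-4H-pyran-4-one | O=C1C=C(C(C/C=C(\C)CO)C2=CC(=O)OC(C)(C)O2)O[C@H](c2cc3c(cc2O[Si](C)(C)C(C)(C)C)O[C@@H](c2ccc(O[Si](C)(C)C(C)(C)C)cc2)[C@@H]3c2cc(O[Si](C)(C)C(C)(C)C)cc(O[Si](C)(C)C(C)(C)C)c2)C1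
F5 | step 11 | 2,2-dimethyl-6-methylidene-4-(trimethylsilyloxy)-6H-1,3-dioxine | C=C1C=C(O[Si](C)(C)C)OC(C)(C)O1
F6 | step 11 | (S)-6-(2-Ar*-2-hydroxyethyl)-2,2-dimethyl-4H-1,3-dioxin-4-one | CC1(C)OC(=O)C=C(C[C@@H](c2cc3c(cc2O[Si](C)(C)C(C)(C)C)O[C@@H](c2ccc(O[Si](C)(C)C(C)(C)C)cc2)[C@@H]3c2cc(O[Si](C)(C)C(C)(C)C)cc(O[Si](C)(C)C(C)(C)C)c2)O)O1
F7 | step 11 | (6S)-6-Ar*-dihydro-2H-pyran-2,4(3H)-dione | O=C1CC(=O)O[C@H](c2cc3c(cc2O[Si](C)(C)C(C)(C)C)O[C@@H](c2ccc(O[Si](C)(C)C(C)(C)C)cc2)[C@@H]3c2cc(O[Si](C)(C)C(C)(C)C)cc(O[Si](C)(C)C(C)(C)C)c2)C1
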